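**Retrosynthetic overview** (labdane numbering: C1–C10 decalin, C11–C16 side chain, C17 on C8, C18/C19 on C4, C20 on C10)
1. The C15–O ester bond is made last by Mitsunobu union of labd-7-ene-2α,15-diol with (Z)-p-coumaric acid, whose Z alkene comes from a Still–Gennari olefination.
2. Ring B is a cyclohexene whose C7=C8 bond lies opposite the ring-fusion bond C5–C10, so C5–C6–C7 and C10–C9–C8 are two three-carbon units joined at both ends. A temporary C6 carbonyl makes the first a double nucleophile (C5, C7); the C8 acetyl with a C9=C10 alkene makes the second a double electrophile (C10, C8).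
3. Both rings therefore close from an open chain in one operation: ring A first by Michael addition (C5–C10), then ring B by aldol condensation (C7=C8). The C2 acetoxy centre relays C10, C5 and C9, and the C6 oxygen is removed afterwards together with the acetates.
4. The open chain is joined at C1–C2 by a catalytic vinylogous aldol reaction that sets C2. Mesityl oxide plus an allylsilane gives C2–C7 with C18/C19; (S)-citronellol (C13 bought) C-acetylated at its alkene carbon gives C1 and C8–C17 with C20.

Key step: step 7

Remark (assumption): in step 5 the sense of induction of the tryptophan-derived oxazaborolidinone is taken from the usual aldehyde–indole stacking model (Re-face addition with the L-tryptophan reagent); if the sense is opposite for this dienol ether, the D-tryptophan antipode is used with no other change.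

Step 1
Reactants: 1 mesityl oxide; 2 allyltrimethylsilane
Product: 3 4,4-dimethylhept-6-en-2-one
Conditions: TiCl4 (1 equiv), CH2Cl2, −78 °C; aq. work-up
Reagents that add atoms: none
Why: Hosomi–Sakurai conjugate allylation, in which TiCl4 activates the enone and the allylsilane adds through its γ-carbon to the β,β-disubstituted terminus, builds the C4 quaternary centre with both methyl groups; no stereocentre is formed.

Step 2
Reactants: 3 4,4-dimethylhept-6-en-2-one
Product: 4 3,3-dimethyl-5-oxohexanal
Conditions: O3, CH2Cl2, −78 °C; then PPh3, −78 °C → rt; used at once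
Reagents that add atoms: ozone, [O-][O+]=O
Why: Ozonolysis with reductive work-up cleaves the terminal alkene to the C2 aldehyde while the saturated ketone is inert; the keto aldehyde is not stored because acid or base would close it by aldol condensation.

Step 3
Reactants: 5 (S)-citronellol; 6 acetic anhydride
Product: 7 (3S)-6-acetyl-3,7-dimethyloct-7-en-1-yl acetate (both C6 epimers)
Conditions: Ac2O (excess), ZnCl2 (1 equiv), CH2Cl2, 0 °C → rt
Reagents that add atoms: none
Why: Ene-type Friedel–Crafts (Kondakov) acylation of the trisubstituted alkene puts the acetyl group on the less substituted alkene carbon (future C9) and the tertiary cation loses a methyl proton to give the β,γ-unsaturated ketone, while the alcohol is acetylated in the same pot; the new centre forms unselectively but becomes trigonal in step 4, and the bought (S)-methyl centre (future C13) is untouched.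

Step 4
Reactants: 7 (3S)-6-acetyl-3,7-dimethyloct-7-en-1-yl acetate
Product: 8 (3S)-6-[1-(tert-butyldimethylsilyloxy)ethylidene]-3,7-dimethyloct-7-en-1-yl acetate (E/Z mixture)
Conditions: TBSOTf, Et3N, CH2Cl2, 0 °C
Reagents that add atoms: tert-butyldimethylsilyl trifluoromethanesulfonate (TBSOTf), CC(C)(C)[Si](C)(C)OS(=O)(=O)C(F)(F)F
Why: Soft enolisation removes the doubly activated hydrogen (allylic and α to the carbonyl) from the O-silylated ketone, so the conjugated 2-silyloxy-1,3-diene should form rather than the terminal enol ether; its geometry is without consequence.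

Step 5
Reactants: 8 silyl dienol ether; 4 3,3-dimethyl-5-oxohexanal
Product: 9 (3S,9S)-6-acetyl-9-hydroxy-3,7,11,11-tetramethyl-13-oxotetradec-6-en-1-yl acetate (E/Z mixture at the enone)
Conditions: (S)-4-(1H-indol-3-ylmethyl)-2-phenyl-3-tosyl-1,3,2-oxazaborolidin-5-one (from N-tosyl-L-tryptophan, 0.5 equiv), i-PrOH (1.1 equiv), EtCN, −78 °C
Reagents that add atoms: none
Why: Vinylogous Mukaiyama aldol addition, in which the shielded, fully substituted α-carbon of the dienol ether leaves the terminal CH2 (γ, future C1) to attack the boron-bound aldehyde (more reactive than the ketone) and the chiral oxazaborolidinone exposes the Re face, sets the (S)-carbinol (future C2), the only stereocentre made by catalysis.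

Step 6
Reactants: 9 hydroxy enone; 6 acetic anhydride
Product: 10 (3S,9S)-6-acetyl-3,7,11,11-tetramethyl-13-oxotetradec-6-ene-1,9-diyl diacetate
Conditions: Ac2O, pyridine, DMAP (cat.), CH2Cl2, 0 °C → rt
Reagents that add atoms: none
Why: DMAP-catalysed acetylation caps the C2 hydroxyl so that it cannot form a hemiketal or cyclic enol ether with the C6 ketone in step 7; the acetate leaves together with the C15 acetate in step 8.

Step 7
Reactants: 10 diacetoxy keto enone
Product: 13 2α,15-diacetoxylabd-7-en-6-one, via seco-diketone 11 (not isolated), via aldol 12 (not isolated)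
Conditions: TsOH·H2O (0.5 equiv), toluene, 80 °C, then reflux (Dean–Stark)
Reagents that add atoms: none
Why: TsOH interconverts the E/Z and β,γ-isomers of the enone and enolises the C6 methyl ketone towards C5; the enol carbon C5 adds to C10 of the protonated enone (a tertiary, hydroxyallyl-cation-like centre) to close ring A and give seco-diketone 11, whose C6-methyl enol (C7) then adds to the C8 carbonyl (aldol 12), and water is lost to close ring B as the 7-en-6-one. The closest known reaction type is the intramolecular Michael addition–aldol condensation cascade of open-chain keto enones (a Robinson annulation run within one chain), in its acid-catalysed form that goes through the more substituted enol. Ring A closes 6-exo-trig at the enone β-carbon and ring B 6-(enolendo)-exo-trig at the C8 carbonyl, followed by dehydration. C10 is set against C2 in a chair transition state for ring A with the C2 acetoxy group equatorial and the acyl-bearing C9 anti to the C1–C2 bond (the alternative puts C2 in A(1,3) strain with the substituents on C9), which leaves the C10 methyl axial and trans to the acetate. C5 and C9 are both α to a ketone in 11 and equilibrate, so ring B should close through the chair-like aldol transition state with the trans ring fusion and the C9 side chain equatorial, and C5 remains correctable afterwards as the α′ centre of the enone. The step needs the aldol to run from C7 to C8 and not from C17 to C6, which is secured because the C6 carbonyl sits on C5 between two fully substituted carbons (a poor acceptor, and its enone would force a vinylic methyl against the C4 methyl groups), while the C4 gem-dimethyl group favours the first closure and no other five- or six-membered ring can form.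

Step 8
Reactants: 13 2α,15-diacetoxylabd-7-en-6-one
Product: 14 labd-7-ene-2α,15-diol
Conditions: LiAlH4/AlCl3 (1:3, AlHCl2 formed in situ), Et2O, 0 °C → rt; aq. sodium potassium tartrate work-up
Reagents that add atoms: none
Why: Mixed-hydride (chloroalane) reduction, in which hydride reduces the enone 1,2 from the open α face and cleaves both acetates and AlHCl2 ionises the axial 6β-aluminate to an allyl cation that takes hydride at the secondary terminus C6, should keep the more substituted C7=C8 alkene, as in the conversion of steroidal 4-en-3-ones into 4-enes; no stereocentre is touched.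

Step 9
Reactants: 15 4-(tert-butyldimethylsilyloxy)benzaldehyde; 16 methyl bis(2,2,2-trifluoroethyl)phosphonoacetate
Product: 17 methyl (Z)-3-[4-(tert-butyldimethylsilyloxy)phenyl]prop-2-enoate
Conditions: KN(SiMe3)2, 18-crown-6, THF, −78 °C
Reagents that add atoms: none
Why: Still–Gennari modification of the Horner–Wadsworth–Emmons reaction, in which the electron-poor phosphonate with a dissociated potassium counter-ion eliminates faster than the adducts equilibrate, should give the (Z)-cinnamate under kinetic control.

Step 10
Reactants: 17 methyl (Z)-4-silyloxycinnamate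
Product: 18 (Z)-4-hydroxycinnamic acid ((Z)-p-coumaric acid)
Conditions: LiOH·H2O, THF/MeOH/H2O, rt, dark; then 1 M HCl to pH 3
Reagents that add atoms: lithium hydroxide (LiOH), [Li+].[OH-]
Why: Saponification of the methyl ester with concomitant cleavage of the base-labile aryl silyl ether; the (Z)-alkene is configurationally stable to hydroxide at room temperature with light excluded.

Step 11
Reactants: 14 labd-7-ene-2α,15-diol; 18 (Z)-p-coumaric acid
Product: 19 (2S,5S,9S,10S,13S)-2-hydroxylabd-7-en-15-yl (Z)-3-(4-hydroxyphenyl)prop-2-enoate (target, CNP0301213.1)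
Conditions: PPh3, DIAD, THF, 0 °C, dark
Reagents that add atoms: none
Why: Mitsunobu esterification activates the alcohol and not the acid, so the (Z)-acid never becomes an acylating species that could isomerise; the primary C15 hydroxyl reacts while the secondary C2 hydroxyl, flanked by two neopentyl-type methylenes, is inert to SN2 displacement, and the carboxylate (far more acidic than the phenol) is the nucleophile.

**Compound list**
1 | mesityl oxide (4-methylpent-3-en-2-one) | CC(C)=CC(C)=O | starting material
2 | allyltrimethylsilane | C=CC[Si](C)(C)C | starting material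
3 | 4,4-dimethylhept-6-en-2-one | CC(=O)CC(C)(C)CC=C | intermediate
4 | 3,3-dimethyl-5-oxohexanal | CC(=O)CC(C)(C)CC=O | intermediate
5 | (S)-citronellol, (3S)-3,7-dimethyloct-6-en-1-ol | CC(C)=CCC[C@H](C)CCO | starting material
6 | acetic anhydride | CC(=O)OC(C)=O | starting material
7 | (3S)-6-acetyl-3,7-dimethyloct-7-en-1-yl acetate (both C6 epimers) | C=C(C)C(C(C)=O)CC[C@H](C)CCOC(C)=O | intermediate
8 | (3S)-6-[1-(tert-butyldimethylsilyloxy)ethylidene]-3,7-dimethyloct-7-en-1-yl acetate (E/Z mixture) | C=C(C)C(CC[C@H](C)CCOC(C)=O)=C(C)O[Si](C)(C)C(C)(C)C | intermediate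
9 | (3S,9S)-6-acetyl-9-hydroxy-3,7,11,11-tetramethyl-13-oxotetradec-6-en-1-yl acetate (E/Z mixture) | CC(=O)C(CC[C@H](C)CCOC(C)=O)=C(C)C[C@@H](O)CC(C)(C)CC(C)=O | intermediate
10 | (3S,9S)-6-acetyl-3,7,11,11-tetramethyl-13-oxotetradec-6-ene-1,9-diyl diacetate (E/Z mixture) | CC(=O)C(CC[C@H](C)CCOC(C)=O)=C(C)C[C@@H](OC(C)=O)CC(C)(C)CC(C)=O | intermediate
11 | 2α,15-diacetoxy-7,8-secolabdane-6,8-dione (ring A closed; drawn with the C5 and C9 configurations that go on to 13) | CC(=O)[C@H]1C(C)(C)C[C@H](OC(C)=O)C[C@]1(C)[C@H](C(C)=O)CC[C@H](C)CCOC(C)=O | intermediate (not isolated)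
12 | 2α,15-diacetoxy-8-hydroxylabdan-6-one (C8 configuration open) | CC1(O)CC(=O)[C@H]2C(C)(C)C[C@H](OC(C)=O)C[C@]2(C)[C@H]1CC[C@H](C)CCOC(C)=O | intermediate (not isolated)
13 | (2S,5S,9S,10R,13S)-2α,15-diacetoxylabd-7-en-6-one | CC1=CC(=O)[C@H]2C(C)(C)C[C@H](OC(C)=O)C[C@]2(C)[C@H]1CC[C@H](C)CCOC(C)=O | intermediate
14 | (2S,5S,9S,10S,13S)-labd-7-ene-2α,15-diol | CC1=CC[C@H]2C(C)(C)C[C@H](O)C[C@]2(C)[C@H]1CC[C@H](C)CCO | intermediate
15 | 4-(tert-butyldimethylsilyloxy)benzaldehyde | O=Cc1ccc(O[Si](C)(C)C(C)(C)C)cc1 | starting material
16 | methyl bis(2,2,2-trifluoroethyl)phosphonoacetate | COC(=O)CP(=O)(OCC(F)(F)F)OCC(F)(F)F | starting material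
17 | methyl (Z)-3-[4-(tert-butyldimethylsilyloxy)phenyl]prop-2-enoate | COC(=O)/C=C\c1ccc(O[Si](C)(C)C(C)(C)C)cc1 | intermediate
18 | (Z)-3-(4-hydroxyphenyl)prop-2-enoic acid | OC(=O)/C=C\c1ccc(O)cc1 | intermediate
19 | (2S,5S,9S,10S,13S)-2-hydroxylabd-7-en-15-yl (Z)-3-(4-hydroxyphenyl)prop-2-enoate | CC1=CC[C@H]2C(C)(C)C[C@H](O)C[C@]2(C)[C@H]1CC[C@H](C)CCOC(=O)/C=C\c1ccc(O)cc1 | target

**Step count:** 11 steps in total. Longest linear sequence: 7 steps (steps 3, 4, 5, 6, 7, 8, 11 from (S)-citronellol; equally steps 1, 2, 5, 6, 7, 8, 11 from mesityl oxide).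

**Steps most likely to fail**

Step 7. The Michael addition at the fully substituted C10 may be slow under protic acid. Drift of the double bond to C1=C10, followed by allylic ionisation and loss of the C2 acetate, or intermolecular condensation, could then take over; the aldol could also close in the other sense. The fallback makes the two bonds in two operations and uses the C2 oxygen as a temporary tether. It sets out from 9. Acid-catalysed cyclodehydration of the δ-hydroxy ketone (PPTS, toluene, 4 Å molecular sieves, 80 °C) should give the cyclic enol ether, 2-substituted 4,4,6-trimethyl-3,4-dihydro-2H-pyran F1, in which C5 is a fixed enol-ether nucleophile. TiCl4 (CH2Cl2, −78 °C) should then bring about an intramolecular Mukaiyama–Michael addition of C5 to C10 through a 2-oxabicyclo[2.2.2]octane oxocarbenium ion in which the bulky C9 arm turns away from the C4 methyl groups. Aqueous work-up should release the cyclohexane hydroxy diketone F2 with the C10 methyl trans to the C2 oxygen. Acetylation (Ac2O, DMAP, pyridine) gives the diacetate F3, the C5 epimer of 11, and TsOH in toluene (epimerisation at C5, aldol condensation) comes back to the route at 13.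

Step 5. Facial selectivity at the aldehyde may be poor with this hindered, ketone-derived dienol ether, and some reaction may pass through the α-carbon. The fallback replaces catalysis by resolution and sets out from 8 and 4. A BF3·OEt2-promoted vinylogous Mukaiyama aldol addition (CH2Cl2, −78 °C) gives the hydroxy enone as both C2 epimers F4. Esterification with (S)-O-methylmandelic acid (DCC, DMAP) gives the diastereomeric mandelates F5, which are taken through the conditions of step 7. The two decalin enones then differ in the relation of all four ring stereocentres to the mandelate and should separate by chromatography. The (2S)-series decalin enone mandelate F6 is treated under the conditions of step 8, which remove the mandelate together with the acetate, and the route is rejoined at 14.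

Step 8. Hydride may be delivered to the tertiary allyl terminus C8, or the cation may lose a proton, so that the double bond leaves C7=C8. The fallback is a stepwise allylic deoxygenation through a π-allylpalladium hydride and sets out from 13. Reduction with NaBH4/CeCl3·7H2O (MeOH, 0 °C) from the open α face gives the 6β-alcohol F7, and acetylation (Ac2O, DMAP, pyridine) the triacetate F8. Pd(PPh3)4 with NaBH4 (THF) should reduce only the allylic acetate, with hydride passing from palladium to the less substituted terminus C6, to give labd-7-ene-2α,15-diyl diacetate F9. K2CO3 in MeOH then comes back to the route at 14.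

Further compounds
F1 | step 7 | (3S)-6-acetyl-3,7-dimethyl-8-[(2S)-4,4,6-trimethyl-3,4-dihydro-2H-pyran-2-yl]oct-6-en-1-yl acetate (cyclic enol ether of 9) | CC1=CC(C)(C)C[C@@H](CC(C)=C(CC[C@H](C)CCOC(C)=O)C(C)=O)O1
F2 | step 7 | 15-acetoxy-2α-hydroxy-7,8-secolabdane-6,8-dione, 5-epimer (acetyl cis to the C2 hydroxyl; C9 epimers) | CC(=O)[C@@H]1C(C)(C)C[C@H](O)C[C@]1(C)C(C(C)=O)CC[C@H](C)CCOC(C)=O
F3 | step 7 | 2α,15-diacetoxy-7,8-secolabdane-6,8-dione, 5-epimer (C9 epimers) | CC(=O)[C@@H]1C(C)(C)C[C@H](OC(C)=O)C[C@]1(C)C(C(C)=O)CC[C@H](C)CCOC(C)=O
F4 | step 5 | (3S)-6-acetyl-9-hydroxy-3,7,11,11-tetramethyl-13-oxotetradec-6-en-1-yl acetate, both C9 epimers | CC(=O)C(CC[C@H](C)CCOC(C)=O)=C(C)CC(O)CC(C)(C)CC(C)=O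
F5 | step 5 | (S)-O-methylmandelates of F4 (two diastereomers) | CC(=O)C(CC[C@H](C)CCOC(C)=O)=C(C)CC(OC(=O)[C@@H](OC)c1ccccc1)CC(C)(C)CC(C)=O
F6 | step 5 | 15-acetoxy-6-oxolabd-7-en-2α-yl (S)-2-methoxy-2-phenylacetate | CC1=CC(=O)[C@H]2C(C)(C)C[C@H](OC(=O)[C@@H](OC)c3ccccc3)C[C@]2(C)[C@H]1CC[C@H](C)CCOC(C)=O
F7 | step 8 | 2α,15-diacetoxylabd-7-en-6β-ol | CC1=C[C@@H](O)[C@H]2C(C)(C)C[C@H](OC(C)=O)C[C@]2(C)[C@H]1CC[C@H](C)CCOC(C)=O
F8 | step 8 | labd-7-ene-2α,6β,15-triyl triacetate | CC1=C[C@@H](OC(C)=O)[C@H]2C(C)(C)C[C@H](OC(C)=O)C[C@]2(C)[C@H]1CC[C@H](C)CCOC(C)=O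
F9 | step 8 | labd-7-ene-2α,15-diyl diacetate | CC1=CC[C@H]2C(C)(C)C[C@H](OC(C)=O)C[C@]2(C)[C@H]1CC[C@H](C)CCOC(C)=O
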